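## Structural features

The target is a saturated oxolane (ring atoms O1, C2, C3, C4, C5) with a 3,4-dihydroxyphenyl group on C2, a hydroxymethyl carbon (C6) on C3, and both a hydroxyl and a 3,4-dimethoxybenzyl group on C4; C5 is a plain O–CH2. C2, C3 and C4 are three adjacent stereocentres, all R, and the aryl group, C6 and the tertiary hydroxyl lie on one face of the ring, so the aryl/C6 pair is the less stable cis arrangement and the benzyl group is trans to C6. The C2–O1 bond is a benzylic ether para to a phenolic oxygen: acid can ionise it (epimerisation at C2, ring opening), hydrogen on palladium can cleave it, and the free catechol is sensitive to air and base. In any open-chain precursor with a C4 carbonyl, the oxygens on C2 and C6 are both β to that carbonyl, so enolisation towards C3 threatens epimerisation and loss of alkoxide. The real difficulty is the fully substituted C4 carbinol, which must be made with defined configuration next to the cis C2/C3 pair without disturbing it. The key step exploits C5 being an unsubstituted methylene between O1 and C4: a C5 carbanion equivalent carried on O1 can add to a C4 benzyl ketone, which forms C4–C5, closes the ring and creates the tertiary alcohol in one event, while the ether oxygen on C6 can steer the carbonyl face.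

## Logic of the disconnections

**19 from 18.** The three O–CH2Ph bonds (two on the catechol, one on the C6 oxygen) are cut last. This keeps the catechol and the primary alcohol masked through all organometallic steps and leaves one neutral operation at the end. The demand is that hydrogenolysis stops before the benzylic C2–O1 ring bond is attacked.

**18 from 16.** The C4–C5 bond is cut. The ring opens, C4 becomes a ketone and C5 becomes a chloromethyl group on O1. One ring and the hardest stereocentre disappear, leaving an acyclic chain whose two stereocentres are in an aldol relationship. The forward step must reduce the C–Cl bond in the presence of the ketone, add faster than the ketone is enolised, and select one carbonyl face.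

**16 from 14.** The C5–Cl bond is exchanged for a C5–S bond. The chloride is too reactive to carry through earlier steps, whereas the sulfide is inert to organomagnesium reagents. The forward step must chlorinate sulfur only, and leave two electron-rich arenes, an enolisable ketone and a benzylic ether alone.

**14 from 10 and 11.** The bond between C4 and the benzylic carbon is cut. This splits off the whole 3,4-dimethoxybenzyl unit as a commercial halide and makes the route convergent. The forward step must add once to the acyl group and must not expose the β-alkoxy ketone to base.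

**10 from 9.** The O1–C5 bond is cut, removing the one-carbon unit from O1. The same group protects O1 during the organomagnesium step, so no separate protecting group is needed. The forward step must work without forming the alkoxide, which would undergo retro-aldol cleavage.

**9 from 8.** The acyl C–N bond is exchanged. This removes the auxiliary and installs an acyl group that accepts exactly one carbon nucleophile. The forward step must attack the exocyclic carbonyl only and must not epimerise C3.

**8 from 4 and 5.** The C2–C3 bond is cut (aldol). Both remaining stereocentres are set together, syn, under auxiliary control, from an achiral aldehyde and an acyl imide. The forward step needs a Z enolate that does not expel the β-benzyloxy group.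

**4 from 1 and 2.** The imide N–C(O) bond is cut, giving a commercial acid and a commercial auxiliary. The forward step is an acylation under conditions mild enough not to eliminate benzyl alcohol.

## Other disconnections considered

**Alternative 1:** The cut goes through C2–C3 and through the bond between the aldehyde oxygen (the later O1) and C6, leading back to 3-(3,4-dimethoxybenzyl)furan A1 and 3,4-bis(pivaloyloxy)benzaldehyde A2. In the forward sense, irradiation would bring about a Paternò–Büchi cycloaddition through a triplet 1,4-biradical and give the exo bicyclic oxetane acetal A3, in which C2 and C3 have the relative configuration of 19.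

- In its favour: one photochemical step joins two simple fragments and delivers every carbon of 19, which is better convergence than the chosen plan offers. Exo selectivity of furan–aryl aldehyde photoadducts is normally high. Later oxidation of the C4=C5 enol ether from the convex face of A3 would place the C4 oxygen cis to C6, as required.
- Against it here: A3 is racemic and the reaction offers no handle for absolute control, so a resolution would be needed. The furan has two different double bonds, and addition at the benzyl-bearing one would compete. In A3 both C5 and C6 are at the aldehyde oxidation level and the ring oxygen bridges C5 and C6, not O1 and C5. The oxetane acetal would therefore have to be opened, C6 reduced, C4 oxidised and O1 re-closed onto C5 with discrimination between two primary positions. The acid this needs endangers the benzylic C2–O bond, and the pivalates must later be removed by base or hydride.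
- Comparison: structurally, the chosen plan never has to move the ring oxygen. Mechanistically, a biradical recombination with substrate-controlled relative configuration is set against an auxiliary-controlled aldol and a polar organosamarium addition; the alternative is equal on the C2/C3 relative configuration and weaker on absolute configuration. In step count it is shorter up to its key step but is expected to be longer overall once the redox adjustments and the resolution are counted.

**Alternative 2:** The cut is the C3–C6 bond (with the C2–H bond), leading back to the (bromomethyl)dimethylsilyl ether A4 of a 2,3-dihydrofuran-3-ol, whose only stereocentre is C4. In the forward sense, tin hydride chain conditions (Bu3SnH/AIBN) would generate the silylmethyl radical, which adds 5-exo-trig to C3 of the enol ether. The resulting C2 radical, benzylic and α to oxygen, takes hydrogen from the tin hydride to give the cis-fused oxolane–oxasilolane A5. Tamao oxidation of the C6–Si bond would then free the C4/C6 diol.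

- Structural note on A5: the radical carbon is C6 itself, so the silicon ring is the five-membered O–Si–C6–C3–C4 ring. A homologue with a second methylene between silicon and C3 would be a six-membered oxasilinane and would oxidise to a hydroxyethyl group; the five-membered ring is the one meant here.
- In its favour: silicon-tethered radical cyclisation followed by Tamao oxidation is an established sequence, so on precedent this key step is better founded than the chosen one. The short tether can only close cis, which fixes C6 cis to the C4 oxygen with certainty. Hydrogen transfer to the convex face of the bicyclic radical would put the aryl group cis to C6, so one stereocentre could relay the other two.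
- Against it here: A4 is a tertiary allylic silyl ether of a cyclic enol ether and is one elimination away from a furan, so aromatisation during silylation or on heating is a real concern. C4 of A4 is an isolated tertiary carbinol centre that would need its own enantioselective synthesis. The C2 configuration rests on the face selectivity of a hydrogen-atom transfer to a planar benzylic radical, which is less dependable than an aldol. Stoichiometric tin must be removed, and two steps follow the key step where the chosen plan needs one.
- Comparison: the two plans are mirror images in logic (C4 first with relay to C3 and C2, against C2/C3 first with C4 set by chelation). The alternative is better on precedent for its key reaction and equal in protecting groups and final deprotection. The chosen plan is better on stability of intermediates, on absolute control and probably on length.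

**Alternative 3:** The cut is the O1–C5 bond, leading back to the syn homopropargylic alcohol A6. In the forward sense, Ph3PAuNTf2 with a quinoline N-oxide as oxygen donor would oxidise the terminal alkyne to an α-oxo gold carbene at C5. O–H insertion of the C2 hydroxyl would close the ring and give the cis oxolan-3-one A7. Addition of 12 to the C4 ketone and debenzylation would then lead through 18 to 19.

- In its favour: gold-catalysed oxidative cyclisation of homopropargylic alcohols to oxolan-3-ones is a known catalytic reaction, so the ring closure is better precedented than the chosen key step. No α-halo ether is needed. The facial selectivity of the later addition to A7 is dictated by the ring (the nucleophile enters trans to the C3 substituent), which is at least as dependable as the chelate control of the chosen plan.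
- Against it here: the cationic gold medium meets a para-alkoxybenzylic alcohol that can ionise. In A7 the C3 hydrogen is α to the ketone and β to the benzyloxy group, so epimerisation to the more stable trans isomer and elimination threaten during cyclisation and during addition of a basic benzylic organometallic. A6 is not an aldol product; making it syn and enantiopure from 8 would take reduction to an aldehyde with an epimerisable α-centre and an alkyne homologation. Ring and C4 stereocentre are made in two separate steps, whereas the chosen key step makes both at once.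
- Comparison: both plans start from the same syn C2/C3 unit. Mechanistically, a carbene O–H insertion followed by a ring-controlled carbonyl addition is set against one chelate-controlled organosamarium addition. The alternative is better on precedent and equal or better on C4 selectivity; the chosen plan is shorter and avoids an enolisable cyclic β-alkoxy ketone. A7 is also the compound through which the fallback for the key step passes.

Key step: step 7

Assumption: ring atoms are numbered O1, C2 (aryl), C3 (bearing C6), C4 (carbinol), C5; with this numbering 19 is (2R,3R,4R), and acyclic intermediates carry systematic locants, which differ.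

## Route

Step 1
Reactants: 1 3-(benzyloxy)propanoic acid; 2 (R)-4-benzyl-1,3-oxazolidin-2-one
Product: 4 (R)-4-benzyl-3-[3-(benzyloxy)propanoyl]-1,3-oxazolidin-2-one, via mixed pivalic anhydride 3 (not isolated)
Conditions: PivCl, Et3N, THF, −20 °C; then LiCl, 2, −20 °C → rt
Reagents that add atoms: none
Why: Mixed-anhydride N-acylation of an oxazolidinone; the LiCl-activated auxiliary attacks the less hindered 3-(benzyloxy)propanoyl carbonyl of 3. No strong base is present, so benzyl alcohol is not eliminated, and the stereocentre of 2 is untouched.

Step 2
Reactants: 4 (R)-4-benzyl-3-[3-(benzyloxy)propanoyl]-1,3-oxazolidin-2-one; 5 3,4-bis(benzyloxy)benzaldehyde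
Product: 8 (R)-4-benzyl-3-[(2R,3R)-3-[3,4-bis(benzyloxy)phenyl]-2-[(benzyloxy)methyl]-3-hydroxypropanoyl]-1,3-oxazolidin-2-one, via Z-boron enolate 6 (not isolated), via boron aldolate 7 (not isolated)
Conditions: Bu2BOTf, iPr2NEt, CH2Cl2, 0 °C; then 5, −78 → 0 °C; pH 7 buffer, MeOH, 30% H2O2, 0 °C
Reagents that add atoms: none
Why: Evans syn-aldol reaction: the Z-boron enolate 6 reacts through a chair Zimmerman–Traxler transition state on the face away from the benzyl group of the auxiliary, which sets ring C3 and ring C2 together as the (R,R) syn pair (the (R)-auxiliary is needed because the (S)-auxiliary gives the (S,S) series with aryl aldehydes). The boron enolate is too weakly basic to expel the β-benzyloxy group, and oxidative work-up releases 8 from 7.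

Step 3
Reactants: 8 (R)-4-benzyl-3-[(2R,3R)-3-[3,4-bis(benzyloxy)phenyl]-2-[(benzyloxy)methyl]-3-hydroxypropanoyl]-1,3-oxazolidin-2-one
Product: 9 (2R,3R)-3-[3,4-bis(benzyloxy)phenyl]-2-[(benzyloxy)methyl]-3-hydroxy-N-methoxy-N-methylpropanamide
Conditions: MeNH(OMe)·HCl, AlMe3, CH2Cl2, −10 → 0 °C; aq. potassium sodium tartrate
Reagents that add atoms: N,O-dimethylhydroxylamine hydrochloride, CNOC.Cl
Why: Aluminium-amide transamination of an aldol imide (Weinreb amide formation); the free β-hydroxyl binds aluminium and directs attack to the exocyclic carbonyl, so the auxiliary is released intact. The medium is not basic, so neither retro-aldol cleavage nor epimerisation is expected.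

Step 4
Reactants: 9 (2R,3R)-3-[3,4-bis(benzyloxy)phenyl]-2-[(benzyloxy)methyl]-3-hydroxy-N-methoxy-N-methylpropanamide
Product: 10 (2R,3R)-3-[3,4-bis(benzyloxy)phenyl]-2-[(benzyloxy)methyl]-N-methoxy-N-methyl-3-[(methylsulfanyl)methoxy]propanamide
Conditions: Me2S, (BzO)2, MeCN, 0 °C
Reagents that add atoms: dimethyl sulfide, CSC
Why: Methylthiomethylation of an alcohol by Pummerer-type generation of the methyl(methylene)sulfonium ion from Me2S and benzoyl peroxide; it needs no alkoxide (which would undergo retro-aldol cleavage) and avoids the oxidation risk of DMSO/Ac2O at a benzylic alcohol. The ether places the future C5 on O1 and protects O1 in step 5.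

Step 5
Reactants: 10 (2R,3R)-3-[3,4-bis(benzyloxy)phenyl]-2-[(benzyloxy)methyl]-N-methoxy-N-methyl-3-[(methylsulfanyl)methoxy]propanamide; 11 4-(chloromethyl)-1,2-dimethoxybenzene (3,4-dimethoxybenzyl chloride)
Product: 14 (3R,4R)-4-[3,4-bis(benzyloxy)phenyl]-3-[(benzyloxy)methyl]-1-(3,4-dimethoxyphenyl)-4-[(methylsulfanyl)methoxy]butan-2-one, via benzylic Grignard reagent 12 (not isolated), via magnesium hemiaminal adduct 13 (not isolated)
Conditions: 11, Mg turnings, THF, 0 °C, slow addition; then 10, THF, −78 → 0 °C; cold aq. NH4Cl
Reagents that add atoms: none
Why: Weinreb ketone synthesis: 12 adds once, and the chelated adduct 13 keeps the carbonyl masked until the cold, mildly acidic quench, so over-addition, loss of the β-alkoxy groups and epimerisation at C3 should be avoided. Slow formation of 12 over excess Mg at 0 °C limits Wurtz coupling.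

Step 6
Reactants: 14 (3R,4R)-4-[3,4-bis(benzyloxy)phenyl]-3-[(benzyloxy)methyl]-1-(3,4-dimethoxyphenyl)-4-[(methylsulfanyl)methoxy]butan-2-one
Product: 16 (3R,4R)-4-[3,4-bis(benzyloxy)phenyl]-3-[(benzyloxy)methyl]-4-(chloromethoxy)-1-(3,4-dimethoxyphenyl)butan-2-one, via chlorosulfonium chloride 15 (not isolated)
Conditions: SO2Cl2 (1.0 equiv), cyclohexene, CH2Cl2, −78 → −20 °C; volatiles removed in vacuo, crude 16 used at once under argon
Reagents that add atoms: sulfuryl chloride, O=S(=O)(Cl)Cl
Why: Sulfuryl chloride cleavage of a methylthiomethyl ether to a chloromethyl ether: chlorination at sulfur gives 15, which collapses to the oxocarbenium/chloride pair and MeSCl. At −78 °C the sulfide reacts far faster than the arenes or the ketone enol, and cyclohexene traps MeSCl as it forms. 16 is a moisture-sensitive alkylating agent and is therefore neither stored nor chromatographed.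

Step 7
Reactants: 16 (3R,4R)-4-[3,4-bis(benzyloxy)phenyl]-3-[(benzyloxy)methyl]-4-(chloromethoxy)-1-(3,4-dimethoxyphenyl)butan-2-one
Product: 18 (3R,4R,5R)-5-[3,4-bis(benzyloxy)phenyl]-4-[(benzyloxy)methyl]-3-(3,4-dimethoxybenzyl)oxolan-3-ol, via alkoxymethylsamarium diiodide 17 (not isolated)
Conditions: SmI2 (3 equiv), THF, −78 → −20 °C, 16 added slowly to the reagent; aq. NH4Cl
Reagents that add atoms: none
Why: Proposed new method: divalent samarium should transfer one electron to the activated C–Cl bond of the α-chloro ether and a second one to the resulting alkoxymethyl radical, giving the alkoxymethylsamarium 17, whose C5 adds to the C4 ketone to give the samarium alkoxide of 18. The closest known reaction types are the SmI2 Barbier hydroxymethylation of ketones with benzyl chloromethyl ether (intermolecular) and the SmI2 Barbier cyclisation of halo ketones; the new element is a chloromethyl ether tethered through its oxygen to the ketone. The oxolane closes in the 5-exo-trig mode (C5 attacks the exocyclic C4=O; ring O1–C2–C3–C4–C5), which is stereoelectronically unhindered and should be faster than bimolecular coupling. The one new stereocentre, C4, is controlled by a six-membered chelate in which trivalent samarium bridges the carbonyl oxygen and the benzyl ether oxygen on C6; because C5 is tethered to C2 and must arrive from that side, the chelated oxygen becomes the hydroxyl cis to C6 and the 3,4-dimethoxybenzyl group ends trans to C6, an arrangement that also avoids eclipsing the two CH2 substituents on C3 and C4. The step needs chemoselectivity for the C–Cl bond over the ketone, which the substrate secures because an unconjugated dialkyl ketone is reduced only slowly by SmI2 in THF without HMPA whereas an α-chloro ether is reduced readily. It also needs addition to outrun proton transfer from the acidic benzylic α-methylene and loss of the β-alkoxy groups, which the intramolecular closure and the low basicity of the organosamarium favour; slow addition of 16 to excess reagent at low temperature limits ionisation of unreacted 16 by Lewis-acidic trivalent samarium. C2 and C3 are not touched.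

Step 8
Reactants: 18 (3R,4R,5R)-5-[3,4-bis(benzyloxy)phenyl]-4-[(benzyloxy)methyl]-3-(3,4-dimethoxybenzyl)oxolan-3-ol
Product: 19 (3R,4R,5R)-5-(3,4-dihydroxyphenyl)-3-(3,4-dimethoxybenzyl)-4-(hydroxymethyl)oxolan-3-ol
Conditions: H2 (1 atm), 10% Pd/C, EtOAc–MeOH, rt, stopped at full debenzylation; filtration under argon
Reagents that add atoms: none
Why: Catalytic hydrogenolysis of two aryl benzyl ethers and one alkyl benzyl ether. The ring C2–O1 bond is a hindered secondary benzylic ether and should be cleaved much more slowly in a neutral medium at 1 atm; methyl ethers and the tertiary alcohol are inert, and no stereocentre is involved.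

## Compound list

1 | 3-(benzyloxy)propanoic acid | OC(=O)CCOCc1ccccc1 | starting material
2 | (R)-4-benzyl-1,3-oxazolidin-2-one | O=C1N[C@H](Cc2ccccc2)CO1 | starting material (auxiliary, recovered in step 3)
3 | 3-(benzyloxy)propanoic pivalic anhydride | CC(C)(C)C(=O)OC(=O)CCOCc1ccccc1 | intermediate (not isolated)
4 | (R)-4-benzyl-3-[3-(benzyloxy)propanoyl]-1,3-oxazolidin-2-one | O=C(CCOCc1ccccc1)N1[C@H](Cc2ccccc2)COC1=O | intermediate
5 | 3,4-bis(benzyloxy)benzaldehyde | O=Cc1ccc(OCc2ccccc2)c(OCc2ccccc2)c1 | starting material
6 | (R)-4-benzyl-3-[(Z)-3-(benzyloxy)-1-(dibutylboryloxy)prop-1-enyl]-1,3-oxazolidin-2-one | CCCCB(CCCC)O/C(=C\COCc1ccccc1)N1[C@H](Cc2ccccc2)COC1=O | intermediate (not isolated)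
7 | O-dibutylboryl aldolate of 8 | CCCCB(CCCC)O[C@@H](c1ccc(OCc2ccccc2)c(OCc2ccccc2)c1)[C@@H](COCc1ccccc1)C(=O)N1[C@H](Cc2ccccc2)COC1=O | intermediate (not isolated)
8 | (R)-4-benzyl-3-[(2R,3R)-3-[3,4-bis(benzyloxy)phenyl]-2-[(benzyloxy)methyl]-3-hydroxypropanoyl]-1,3-oxazolidin-2-one | O[C@@H](c1ccc(OCc2ccccc2)c(OCc2ccccc2)c1)[C@@H](COCc1ccccc1)C(=O)N1[C@H](Cc2ccccc2)COC1=O | intermediate
9 | (2R,3R)-3-[3,4-bis(benzyloxy)phenyl]-2-[(benzyloxy)methyl]-3-hydroxy-N-methoxy-N-methylpropanamide | O[C@@H](c1ccc(OCc2ccccc2)c(OCc2ccccc2)c1)[C@@H](COCc1ccccc1)C(=O)N(C)OC | intermediate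
10 | (2R,3R)-3-[3,4-bis(benzyloxy)phenyl]-2-[(benzyloxy)methyl]-N-methoxy-N-methyl-3-[(methylsulfanyl)methoxy]propanamide | CSCO[C@@H](c1ccc(OCc2ccccc2)c(OCc2ccccc2)c1)[C@@H](COCc1ccccc1)C(=O)N(C)OC | intermediate
11 | 4-(chloromethyl)-1,2-dimethoxybenzene (3,4-dimethoxybenzyl chloride) | COc1ccc(CCl)cc1OC | starting material
12 | (3,4-dimethoxybenzyl)magnesium chloride | COc1ccc(C[Mg]Cl)cc1OC | intermediate (not isolated)
13 | chloromagnesium alkoxide of the N-methoxy-N-methyl hemiaminal from 10 and 12 (hemiaminal carbon undefined) | CSCO[C@@H](c1ccc(OCc2ccccc2)c(OCc2ccccc2)c1)[C@@H](COCc1ccccc1)C(O[Mg]Cl)(Cc1ccc(OC)c(OC)c1)N(C)OC | intermediate (not isolated)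
14 | (3R,4R)-4-[3,4-bis(benzyloxy)phenyl]-3-[(benzyloxy)methyl]-1-(3,4-dimethoxyphenyl)-4-[(methylsulfanyl)methoxy]butan-2-one | CSCO[C@@H](c1ccc(OCc2ccccc2)c(OCc2ccccc2)c1)[C@@H](COCc1ccccc1)C(=O)Cc1ccc(OC)c(OC)c1 | intermediate
15 | chloro(methyl)sulfonium chloride of 14 (sulfur undefined) | C[S+](Cl)CO[C@@H](c1ccc(OCc2ccccc2)c(OCc2ccccc2)c1)[C@@H](COCc1ccccc1)C(=O)Cc1ccc(OC)c(OC)c1.[Cl-] | intermediate (not isolated)
16 | (3R,4R)-4-[3,4-bis(benzyloxy)phenyl]-3-[(benzyloxy)methyl]-4-(chloromethoxy)-1-(3,4-dimethoxyphenyl)butan-2-one | ClCO[C@@H](c1ccc(OCc2ccccc2)c(OCc2ccccc2)c1)[C@@H](COCc3ccccc3)C(=O)Cc4ccc(OC)c(OC)c4 | intermediate (precursor of the key step, used crude)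
17 | alkoxymethylsamarium diiodide from 16 | I[Sm](I)CO[C@@H](c1ccc(OCc2ccccc2)c(OCc2ccccc2)c1)[C@@H](COCc1ccccc1)C(=O)Cc1ccc(OC)c(OC)c1 | intermediate (not isolated)
18 | (3R,4R,5R)-5-[3,4-bis(benzyloxy)phenyl]-4-[(benzyloxy)methyl]-3-(3,4-dimethoxybenzyl)oxolan-3-ol | COc1ccc(C[C@]2(O)CO[C@@H](c3ccc(OCc4ccccc4)c(OCc4ccccc4)c3)[C@H]2COCc5ccccc5)cc1OC | intermediate (product of the key step)
19 | (3R,4R,5R)-5-(3,4-dihydroxyphenyl)-3-(3,4-dimethoxybenzyl)-4-(hydroxymethyl)oxolan-3-ol | COc1ccc(C[C@]2(O)CO[C@@H](c3ccc(O)c(O)c3)[C@H]2CO)cc1OC | target

## Step count and least certain steps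

Total: 8 steps. Longest linear sequence: 8 steps (1 → 4 → 8 → 9 → 10 → 14 → 16 → 18 → 19).

**Step 7 (key step).**
- Most likely failure: electron transfer to the C–Cl bond is too slow at temperatures where 16 is stable. Trivalent samarium then ionises the chloromethyl ether (Friedel–Crafts attack on the C2 aryl ring, hydrolysis on work-up). Alternatively the alkoxymethylsamarium is protonated by the acidic benzylic α-methylene, or undergoes a 1,2-Wittig shift of the benzylic C2, before it adds.
- Second risk: incomplete facial selectivity if chelation to the C6 oxygen does not dominate.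
- Fallback (known reaction types only), from 10 back to 18: 10 would be homologated with chloromethyllithium (ICH2Cl, MeLi·LiBr, THF, −78 °C), which stops at the chelated adduct, to give the chloromethyl ketone (3R,4R)-4-[3,4-bis(benzyloxy)phenyl]-3-[(benzyloxy)methyl]-1-chloro-4-[(methylsulfanyl)methoxy]butan-2-one F1. Removal of the methylthiomethyl group (MeI, NaHCO3, aqueous acetone) would free the C2 hydroxyl in (3R,4R)-4-[3,4-bis(benzyloxy)phenyl]-3-[(benzyloxy)methyl]-1-chloro-4-hydroxybutan-2-one F2. Ag2O in CH2Cl2 would close O1 onto C5 by intramolecular Williamson etherification (5-exo-tet) to (4R,5R)-5-[3,4-bis(benzyloxy)phenyl]-4-[(benzyloxy)methyl]oxolan-3-one F3 (the same compound as A7). Addition of 12 with CeCl3 at −78 °C, from the ring face opposite the cis substituents on C2 and C3, would give 18.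

**Step 6.**
- Most likely failure: decomposition of 16 by ionisation or hydrolysis during concentration, and carry-over of sulfur by-products that consume SmI2. Competing electrophilic chlorination of the dimethoxyphenyl ring or of the ketone α-position is less likely at −78 °C with one equivalent.
- Fallback, from 14 back to 18: the cleavage would be run as before, but the cold solution of 16 would be treated with sodium pyridine-2-sulfinate in MeCN to give the bench-stable (3R,4R)-4-[3,4-bis(benzyloxy)phenyl]-3-[(benzyloxy)methyl]-1-(3,4-dimethoxyphenyl)-4-[(pyridin-2-ylsulfonyl)methoxy]butan-2-one F4, which can be chromatographed. α-Alkoxy 2-pyridyl sulfones are an established class of donors in SmI2 Barbier additions to carbonyl compounds, so SmI2 in THF would be expected to convert F4 to 18 through the same organosamarium 17.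

**Step 5.**
- Most likely failure: Wurtz-type homocoupling while 12 is formed from the electron-rich benzylic chloride, and deprotonation in place of addition by the basic benzylic reagent, leading to epimerisation at C3 or loss of alkoxide.
- Fallback, from 8 back to 14: the auxiliary of 8 would be displaced by LiSEt (THF, 0 °C) to give S-ethyl (2R,3R)-3-[3,4-bis(benzyloxy)phenyl]-2-[(benzyloxy)methyl]-3-hydroxypropanethioate F5. Me2S/(BzO)2 as in step 4 would give its methylthiomethyl ether, S-ethyl (2R,3R)-3-[3,4-bis(benzyloxy)phenyl]-2-[(benzyloxy)methyl]-3-[(methylsulfanyl)methoxy]propanethioate F6. Fukuyama coupling of F6 (PdCl2(PPh3)2, THF–toluene, rt) with (3,4-dimethoxybenzyl)zinc chloride F7, made from 11 with Zn dust and LiCl without Wurtz coupling, would give 14 under non-basic conditions.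

**Step 8.**
- Most likely failure: over-reduction, that is hydrogenolysis of the ring C2–O1 bond once the para hydroxyl is free. The alkyl benzyl ether on the C6 oxygen is the slowest to leave, so the free catechol stays on the catalyst for some time.
- Fallback, from 18 back to 19: a short hydrogenolysis (H2, Pd/C, EtOAc) would remove only the two aryl benzyl ethers and give 4-[(2R,3R,4R)-3-[(benzyloxy)methyl]-4-(3,4-dimethoxybenzyl)-4-hydroxyoxolan-2-yl]benzene-1,2-diol F8. Ac2O/pyridine at 0 °C would give the electron-poorer 4-[(2R,3R,4R)-3-[(benzyloxy)methyl]-4-(3,4-dimethoxybenzyl)-4-hydroxyoxolan-2-yl]-1,2-phenylene diacetate F9, in which the benzylic ring ether is deactivated. Hydrogenolysis of the remaining benzyl ether would give 4-[(2R,3R,4R)-4-(3,4-dimethoxybenzyl)-4-hydroxy-3-(hydroxymethyl)oxolan-2-yl]-1,2-phenylene diacetate F10, and K2CO3 in degassed MeOH at 0 °C would release 19.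

## Further compounds

F1 | step 7 | (3R,4R)-4-[3,4-bis(benzyloxy)phenyl]-3-[(benzyloxy)methyl]-1-chloro-4-[(methylsulfanyl)methoxy]butan-2-one | CSCO[C@@H](c1ccc(OCc2ccccc2)c(OCc2ccccc2)c1)[C@@H](COCc1ccccc1)C(=O)CCl
F2 | step 7 | (3R,4R)-4-[3,4-bis(benzyloxy)phenyl]-3-[(benzyloxy)methyl]-1-chloro-4-hydroxybutan-2-one | O[C@@H](c1ccc(OCc2ccccc2)c(OCc2ccccc2)c1)[C@@H](COCc1ccccc1)C(=O)CCl
F3 | step 7 | (4R,5R)-5-[3,4-bis(benzyloxy)phenyl]-4-[(benzyloxy)methyl]oxolan-3-one | O=C1CO[C@@H](c2ccc(OCc3ccccc3)c(OCc3ccccc3)c2)[C@H]1COCc4ccccc4
F4 | step 6 | (3R,4R)-4-[3,4-bis(benzyloxy)phenyl]-3-[(benzyloxy)methyl]-1-(3,4-dimethoxyphenyl)-4-[(pyridin-2-ylsulfonyl)methoxy]butan-2-one | O=S(=O)(CO[C@@H](c1ccc(OCc2ccccc2)c(OCc2ccccc2)c1)[C@@H](COCc1ccccc1)C(=O)Cc1ccc(OC)c(OC)c1)c1ccccn1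
F5 | step 5 | S-ethyl (2R,3R)-3-[3,4-bis(benzyloxy)phenyl]-2-[(benzyloxy)methyl]-3-hydroxypropanethioate | O[C@@H](c1ccc(OCc2ccccc2)c(OCc2ccccc2)c1)[C@@H](COCc1ccccc1)C(=O)SCC
F6 | step 5 | S-ethyl (2R,3R)-3-[3,4-bis(benzyloxy)phenyl]-2-[(benzyloxy)methyl]-3-[(methylsulfanyl)methoxy]propanethioate | CSCO[C@@H](c1ccc(OCc2ccccc2)c(OCc2ccccc2)c1)[C@@H](COCc1ccccc1)C(=O)SCC
F7 | step 5 | (3,4-dimethoxybenzyl)zinc chloride | COc1ccc(C[Zn]Cl)cc1OC
F8 | step 8 | 4-[(2R,3R,4R)-3-[(benzyloxy)methyl]-4-(3,4-dimethoxybenzyl)-4-hydroxyoxolan-2-yl]benzene-1,2-diol | COc1ccc(C[C@]2(O)CO[C@@H](c3ccc(O)c(O)c3)[C@H]2COCc4ccccc4)cc1OC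
F9 | step 8 | 4-[(2R,3R,4R)-3-[(benzyloxy)methyl]-4-(3,4-dimethoxybenzyl)-4-hydroxyoxolan-2-yl]-1,2-phenylene diacetate | COc1ccc(C[C@]2(O)CO[C@@H](c3ccc(OC(C)=O)c(OC(C)=O)c3)[C@H]2COCc4ccccc4)cc1OC
F10 | step 8 | 4-[(2R,3R,4R)-4-(3,4-dimethoxybenzyl)-4-hydroxy-3-(hydroxymethyl)oxolan-2-yl]-1,2-phenylene diacetate | COc1ccc(C[C@]2(O)CO[C@@H](c3ccc(OC(C)=O)c(OC(C)=O)c3)[C@H]2CO)cc1OC
A1 | alternative 1 | 3-(3,4-dimethoxybenzyl)furan | COc1ccc(Cc2ccoc2)cc1OC
A2 | alternative 1 | 3,4-bis(pivaloyloxy)benzaldehyde | O=Cc1ccc(OC(=O)C(C)(C)C)c(OC(=O)C(C)(C)C)c1
A3 | alternative 1 | exo-6-[3,4-bis(pivaloyloxy)phenyl]-4-(3,4-dimethoxybenzyl)-2,7-dioxabicyclo[3.2.0]hept-3-ene (racemic; enantiomer with the C2 and C3 configuration of 19 written) | O1[C@@H](c3ccc(OC(=O)C(C)(C)C)c(OC(=O)C(C)(C)C)c3)[C@@H]2C(Cc4ccc(OC)c(OC)c4)=CO[C@H]12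
A4 | alternative 2 | (R)-{[5-[3,4-bis(benzyloxy)phenyl]-3-(3,4-dimethoxybenzyl)-2,3-dihydrofuran-3-yl]oxy}(bromomethyl)dimethylsilane | COc1ccc(C[C@]2(O[Si](C)(C)CBr)COC(c3ccc(OCc4ccccc4)c(OCc4ccccc4)c3)=C2)cc1OC
A5 | alternative 2 | cis-fused oxolane–2,2-dimethyl-1,2-oxasilolane (ring O–Si–C6–C3–C4) with C2 3,4-bis(benzyloxy)phenyl and C4 3,4-dimethoxybenzyl, C2, C3 and C4 as in 19 | COc1ccc(C[C@]2(O[Si](C)(C)C3)CO[C@@H](c4ccc(OCc5ccccc5)c(OCc5ccccc5)c4)[C@H]23)cc1OC
A6 | alternative 3 | (1R,2R)-1-[3,4-bis(benzyloxy)phenyl]-2-[(benzyloxy)methyl]but-3-yn-1-ol | O[C@@H](c1ccc(OCc2ccccc2)c(OCc2ccccc2)c1)[C@@H](COCc1ccccc1)C#C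
A7 | alternative 3 | (4R,5R)-5-[3,4-bis(benzyloxy)phenyl]-4-[(benzyloxy)methyl]oxolan-3-one | O=C1CO[C@@H](c2ccc(OCc3ccccc3)c(OCc3ccccc3)c2)[C@H]1COCc4ccccc4
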